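Atom numbers are halimane numbers. Ring A is C1–C5 plus C10, and C4 bears CH3 and CO2H. Ring B is C5–C10, with C17 the methyl on C8 and C20 the methyl on C9. The side chain is C11–C16.
Cuts: the propionate O–acyl bond; C12–C13 (B-alkyl Suzuki–Miyaura); C9–C11 together with the C1=C10 olefin (vinyl conjugate addition to a C1-keto C9=C10 enone, then enolate → triflate → H); ring B at C6–C7 and C9–C10 in one step; C5–C6 (nitromethane); ring A (Diels–Alder).
Enabling feature: the C1=C10 olefin beside quaternary C9 is the footprint of a C1 enolate, so the enone C9=C10–C1=O is a valid precursor. The unit C7–C8(C17)–C9(C20) of ring B is then simply 3-methylbut-3-en-2-one, and C6 and C10 of ring A are both nucleophilic in a γ-nitro ketone.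
Forward order: ring A is made first. Ring B is added by a nitro-Michael/aldol-condensation [3+3] domino. The nitro helper and the C1 oxygen are then removed, and the chain is joined last.
Stereochemistry: C4 comes from a catalytic asymmetric Diels–Alder reaction, C5 from catalyst-matched axial Michael attack, C8 from equilibration in the key step, and C9 from axial attack anti to C17. The E olefin comes from an E enol triflate.

Key step: step 5

Remark: the sense of induction of the two chiral organocatalysts (steps 1 and 4) is fixed by choosing the antipode or pseudo-enantiomer that leads to the configuration drawn.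

Step 1
Reactants: 1 (E)-3-(tert-butyldimethylsilyloxy)-N,N-dimethylbuta-1,3-dien-1-amine; 2 methacrolein
Product: 4 (S)-1-methyl-4-oxocyclohex-2-ene-1-carbaldehyde, via Diels–Alder adduct 3 (not isolated)
Conditions: 1-naphthyl-TADDOL (20 mol %, antipode that gives S), toluene, −80 °C; then aq HF, MeCN, 0 °C
Reagents that add atoms: none
Why: Hydrogen-bond-catalysed Diels–Alder reaction of an aminosiloxydiene with an α-substituted enal, in which the amino terminus bonds to the α-carbon (ortho/para rule), the diol-bound aldehyde is attacked on its open face so that quaternary C4 is set as S, and HF then removes the silyl group and triggers β-elimination of the amine to the enone.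

Step 2
Reactants: 4 (S)-1-methyl-4-oxocyclohex-2-ene-1-carbaldehyde
Product: 5 (S)-1-methyl-4-oxocyclohex-2-ene-1-carboxylic acid
Conditions: NaClO2, NaH2PO4, 2-methylbut-2-ene, t-BuOH/H2O, 0 °C to rt
Reagents that add atoms: sodium chlorite [Na+].[O-]Cl=O
Why: The Pinnick oxidation is selective for the aldehyde, leaves the electron-poor enone alone and cannot disturb the quaternary centre.

Step 3
Reactants: 5 (S)-1-methyl-4-oxocyclohex-2-ene-1-carboxylic acid
Product: 6 methyl (S)-1-methyl-4-oxocyclohex-2-ene-1-carboxylate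
Conditions: MeI, K2CO3, DMF, rt
Reagents that add atoms: iodomethane CI
Why: Carboxylate O-alkylation (SN2 on MeI) avoids acyl activation at the hindered tertiary carboxyl group.

Step 4
Reactants: 6 methyl (S)-1-methyl-4-oxocyclohex-2-ene-1-carboxylate; 7 nitromethane
Product: 8 methyl (1S,2S)-1-methyl-2-(nitromethyl)-4-oxocyclohexane-1-carboxylate
Conditions: 9-amino-9-deoxy-epi-cinchona alkaloid (20 mol %, pseudo-enantiomer matched to 2S), PhCO2H (40 mol %), 7 (10 equiv), THF, 40 °C
Reagents that add atoms: none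
Why: Iminium-catalysed asymmetric nitro-Michael addition, in which the primary-amine catalyst directs attack on the β-carbon C5 to the face opposite the pseudo-axial ester (axial, antiperiplanar attack on the half-chair), so catalyst and substrate act in the same sense and C6 ends trans to the ester (C5 = S).

Step 5
Reactants: 8 methyl (1S,2S)-1-methyl-2-(nitromethyl)-4-oxocyclohexane-1-carboxylate; 9 3-methylbut-3-en-2-one
Product: 12 methyl (1S,6R,8R,8aS)-1,5,6-trimethyl-8-nitro-4-oxo-1,2,3,4,6,7,8,8a-octahydronaphthalene-1-carboxylate, via Michael adduct 10 (not isolated), via ketol 11 (not isolated)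
Conditions: NaOMe (1.5 equiv), MeOH, 0 °C, slow addition of 9; then 65 °C; AcOH quench at 0 °C
Reagents that add atoms: none
Why: Domino nitro-Michael addition/intramolecular aldol condensation, a formal [3+3] carbocyclisation whose closest known relatives are the base-mediated Michael–aldol annulations of γ-nitro ketones and 1,3-dicarbonyl compounds with enones and the cyclodehydration of 1,7-diketones to 1-acylcyclohexenes. Methoxide deprotonates only the CH2NO2 group, the nitronate carbon C6 adds to the CH2 terminus C7 of 9 (first bond), and after proton exchange the C10 enolate of the ring ketone attacks the new methyl ketone C9 and water is lost by E1cB (second bond, formed as C9=C10). Ring B closes in the 6-(enolexo)-exo-trig mode. C5 is carried through unchanged, whereas C8 (α to the ketone in 10, γ to the enone in 12) and C6 (α to nitro) stay epimerisable, so all isomers should drain into one: the C5 centre locks the half-chair of ring B with H5 pseudo-axial, and allylic 1,2-strain with the C20 methyl on C9 pushes the C17 methyl into the pseudo-axial position on the opposite face, which is 8R in halimane numbering. Chemoselectivity rests on the large acidity gap between nitroalkane and ketone (no Robinson-type reaction of the ketone enolates), a second Michael addition is blocked by the branching at C5 and C4, and of the two possible six-ring aldols only C10→C9 can dehydrate, so the bridged C8→C1 ketol reverts.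

Step 6
Reactants: 12 methyl (1S,6R,8R,8aS)-1,5,6-trimethyl-8-nitro-4-oxo-1,2,3,4,6,7,8,8a-octahydronaphthalene-1-carboxylate
Product: 13 methyl (1S,6R,8aS)-1,5,6-trimethyl-4-oxo-1,2,3,4,6,7,8,8a-octahydronaphthalene-1-carboxylate
Conditions: Bu3SnH (3 equiv), AIBN (0.3 equiv), toluene, 110 °C
Reagents that add atoms: none
Why: Radical denitration (the stannyl radical adds to a nitro oxygen, C–N scission gives the secondary C6 radical, which takes H from Bu3SnH), in which the fully substituted, hindered enone is a poor partner for the stannyl radical and no stereocentre of the target is involved.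

Step 7
Reactants: 13 methyl (1S,6R,8aS)-1,5,6-trimethyl-4-oxo-1,2,3,4,6,7,8,8a-octahydronaphthalene-1-carboxylate; 14 vinylmagnesium bromide
Product: 15 methyl (1S,5S,6R,8aS)-5-ethenyl-1,5,6-trimethyl-4-(trimethylsilyloxy)-1,2,3,5,6,7,8,8a-octahydronaphthalene-1-carboxylate
Conditions: CuBr·SMe2 (20 mol %), Me3SiCl, HMPA, THF, −78 to −30 °C; Et3N, cold aq NaHCO3
Reagents that add atoms: chlorotrimethylsilane C[Si](C)(C)Cl
Why: Copper-catalysed, Me3SiCl-accelerated conjugate addition to a 2-alkylidenecyclohexanone (the pulegone type of acceptor), in which vinyl attacks C9 axially on the face anti to the pseudo-axial C17 methyl, which is also the chair-forming trajectory, so C9 is set as S and the C1 enolate is caught regiospecifically as its silyl ether.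

Step 8
Reactants: 15 methyl (1S,5S,6R,8aS)-5-ethenyl-1,5,6-trimethyl-4-(trimethylsilyloxy)-1,2,3,5,6,7,8,8a-octahydronaphthalene-1-carboxylate
Product: 16 methyl (1S,5S,6R,8aS)-5-ethenyl-1,5,6-trimethyl-4-(trifluoromethylsulfonyloxy)-1,2,3,5,6,7,8,8a-octahydronaphthalene-1-carboxylate
Conditions: CsF, PhNTf2, DME, rt
Reagents that add atoms: N-phenylbis(trifluoromethanesulfonimide) O=S(=O)(N(c1ccccc1)S(=O)(=O)C(F)(F)F)C(F)(F)F
Why: Fluoride-induced desilylation releases the regiodefined C1(10) enolate, which is O-sulfonylated before it can equilibrate (regiospecific enol triflate formation).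

Step 9
Reactants: 16 methyl (1S,5S,6R,8aS)-5-ethenyl-1,5,6-trimethyl-4-(trifluoromethylsulfonyloxy)-1,2,3,5,6,7,8,8a-octahydronaphthalene-1-carboxylate
Product: 17 methyl (1S,5S,6R,8aS)-5-ethenyl-1,5,6-trimethyl-1,2,3,5,6,7,8,8a-octahydronaphthalene-1-carboxylate
Conditions: Pd(OAc)2 (5 mol %), PPh3 (10 mol %), HCO2H, n-Bu3N, DMF, 60 °C
Reagents that add atoms: none
Why: Palladium-catalysed formate reduction of an enol triflate replaces C–O by C–H without moving the double bond, which fixes the C1=C10 olefin, and the vinyl group and the ester are inert.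

Step 10
Reactants: 18 methyl acetoacetate
Product: 19 methyl (E)-3-(trifluoromethylsulfonyloxy)but-2-enoate
Conditions: Tf2O, aq Me4NOH, hexanes, 5 °C
Reagents that add atoms: trifluoromethanesulfonic anhydride O=S(=O)(OS(=O)(=O)C(F)(F)F)C(F)(F)F
Why: O-Triflation of the acetoacetate enolate with a non-chelating ammonium counter-ion goes through the open E enolate and gives the E enol triflate that carries the geometry of the C13=C14 olefin.

Step 11
Reactants: 17 methyl (1S,5S,6R,8aS)-5-ethenyl-1,5,6-trimethyl-1,2,3,5,6,7,8,8a-octahydronaphthalene-1-carboxylate; 19 methyl (E)-3-(trifluoromethylsulfonyloxy)but-2-enoate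
Product: 21 methyl (1S,5S,6R,8aS)-5-[(E)-5-methoxy-3-methyl-5-oxopent-3-en-1-yl]-1,5,6-trimethyl-1,2,3,5,6,7,8,8a-octahydronaphthalene-1-carboxylate, via B-alkyl borane 20 (not isolated)
Conditions: 9-BBN-H, THF, rt; then 19, Pd(dppf)Cl2 (5 mol %), aq K3PO4, DMF, rt to 50 °C
Reagents that add atoms: none
Why: Anti-Markovnikov hydroboration by 9-BBN-H picks the monosubstituted vinyl group over the trisubstituted ring olefin, and the B-alkyl Suzuki–Miyaura coupling joins C12 to C13 with retention of the E geometry.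

Step 12
Reactants: 21 methyl (1S,5S,6R,8aS)-5-[(E)-5-methoxy-3-methyl-5-oxopent-3-en-1-yl]-1,5,6-trimethyl-1,2,3,5,6,7,8,8a-octahydronaphthalene-1-carboxylate
Product: 22 methyl (1S,5S,6R,8aS)-5-[(E)-5-hydroxy-3-methylpent-3-en-1-yl]-1,5,6-trimethyl-1,2,3,5,6,7,8,8a-octahydronaphthalene-1-carboxylate
Conditions: i-Bu2AlH (2.2 equiv), CH2Cl2, −78 °C; aq potassium sodium tartrate
Reagents that add atoms: none
Why: i-Bu2AlH reduces the exposed conjugated ester to the allylic alcohol at low temperature, while the tertiary C18 ester is too hindered to react (chemoselective 1,2-reduction).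

Step 13
Reactants: 22 methyl (1S,5S,6R,8aS)-5-[(E)-5-hydroxy-3-methylpent-3-en-1-yl]-1,5,6-trimethyl-1,2,3,5,6,7,8,8a-octahydronaphthalene-1-carboxylate
Product: 23 (1S,5S,6R,8aS)-5-[(E)-5-hydroxy-3-methylpent-3-en-1-yl]-1,5,6-trimethyl-1,2,3,5,6,7,8,8a-octahydronaphthalene-1-carboxylic acid
Conditions: NaSEt, DMF, 100 °C; then AcOH
Reagents that add atoms: none
Why: SN2 dealkylation of the methyl ester by thiolate attacks the methyl carbon and not the shielded carbonyl, needs no strong acid, and so leaves the acid-labile C1=C10 olefin and the allylic alcohol untouched.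

Step 14
Reactants: 23 (1S,5S,6R,8aS)-5-[(E)-5-hydroxy-3-methylpent-3-en-1-yl]-1,5,6-trimethyl-1,2,3,5,6,7,8,8a-octahydronaphthalene-1-carboxylic acid; 24 propionic anhydride
Product: 25 (1S,5S,6R,8aS)-1,5,6-trimethyl-5-[(E)-3-methyl-5-(propanoyloxy)pent-3-en-1-yl]-1,2,3,5,6,7,8,8a-octahydronaphthalene-1-carboxylic acid
Conditions: pyridine, DMAP (10 mol %), CH2Cl2, 0 °C to rt; then H2O/THF
Reagents that add atoms: none
Why: DMAP-catalysed acylation esterifies the primary allylic alcohol, and any mixed anhydride formed at the hindered acid is hydrolysed back in the aqueous work-up.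

Compound list
1 | (E)-3-(tert-butyldimethylsilyloxy)-N,N-dimethylbuta-1,3-dien-1-amine | CN(C)/C=C/C(=C)O[Si](C)(C)C(C)(C)C | starting material
2 | methacrolein | CC(=C)C=O | starting material
3 | (1S,2R)-4-(tert-butyldimethylsilyloxy)-2-(dimethylamino)-1-methylcyclohex-3-ene-1-carbaldehyde | O=C[C@@]1(C)CCC(O[Si](C)(C)C(C)(C)C)=C[C@H]1N(C)C | intermediate
4 | (S)-1-methyl-4-oxocyclohex-2-ene-1-carbaldehyde | O=C[C@]1(C)C=CC(=O)CC1 | intermediate
5 | (S)-1-methyl-4-oxocyclohex-2-ene-1-carboxylic acid | OC(=O)[C@]1(C)C=CC(=O)CC1 | intermediate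
6 | methyl (S)-1-methyl-4-oxocyclohex-2-ene-1-carboxylate | COC(=O)[C@]1(C)C=CC(=O)CC1 | intermediate
7 | nitromethane | C[N+](=O)[O-] | starting material
8 | methyl (1S,2S)-1-methyl-2-(nitromethyl)-4-oxocyclohexane-1-carboxylate | COC(=O)[C@@]1(C)CCC(=O)C[C@@H]1C[N+](=O)[O-] | intermediate
9 | 3-methylbut-3-en-2-one | CC(=C)C(C)=O | starting material
10 | methyl (1S,2S)-1-methyl-2-(3-methyl-1-nitro-4-oxopentyl)-4-oxocyclohexane-1-carboxylate (epimers in the side chain) | COC(=O)[C@@]1(C)CCC(=O)C[C@@H]1C(CC(C)C(C)=O)[N+](=O)[O-] | intermediate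
11 | methyl (1S,8aS)-5-hydroxy-1,5,6-trimethyl-8-nitro-4-oxodecahydronaphthalene-1-carboxylate (equilibrating isomers) | COC(=O)[C@@]1(C)CCC(=O)C2[C@@H]1C(CC(C)C2(C)O)[N+](=O)[O-] | intermediate
12 | methyl (1S,6R,8R,8aS)-1,5,6-trimethyl-8-nitro-4-oxo-1,2,3,4,6,7,8,8a-octahydronaphthalene-1-carboxylate | COC(=O)[C@@]1(C)CCC(=O)C2=C(C)[C@H](C)C[C@@H]([N+](=O)[O-])[C@H]12 | intermediate
13 | methyl (1S,6R,8aS)-1,5,6-trimethyl-4-oxo-1,2,3,4,6,7,8,8a-octahydronaphthalene-1-carboxylate | COC(=O)[C@@]1(C)CCC(=O)C2=C(C)[C@H](C)CC[C@H]12 | intermediate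
14 | vinylmagnesium bromide | C=C[Mg]Br | starting material
15 | methyl (1S,5S,6R,8aS)-5-ethenyl-1,5,6-trimethyl-4-(trimethylsilyloxy)-1,2,3,5,6,7,8,8a-octahydronaphthalene-1-carboxylate | COC(=O)[C@@]1(C)CCC(O[Si](C)(C)C)=C2[C@@H]1CC[C@@H](C)[C@]2(C)C=C | intermediate
16 | methyl (1S,5S,6R,8aS)-5-ethenyl-1,5,6-trimethyl-4-(trifluoromethylsulfonyloxy)-1,2,3,5,6,7,8,8a-octahydronaphthalene-1-carboxylate | COC(=O)[C@@]1(C)CCC(OS(=O)(=O)C(F)(F)F)=C2[C@@H]1CC[C@@H](C)[C@]2(C)C=C | intermediate
17 | methyl (1S,5S,6R,8aS)-5-ethenyl-1,5,6-trimethyl-1,2,3,5,6,7,8,8a-octahydronaphthalene-1-carboxylate | COC(=O)[C@@]1(C)CCC=C2[C@@H]1CC[C@@H](C)[C@]2(C)C=C | intermediate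
18 | methyl acetoacetate | COC(=O)CC(C)=O | starting material
19 | methyl (E)-3-(trifluoromethylsulfonyloxy)but-2-enoate | COC(=O)/C=C(\C)OS(=O)(=O)C(F)(F)F | intermediate
20 | methyl (1S,5S,6R,8aS)-5-[2-(9-borabicyclo[3.3.1]nonan-9-yl)ethyl]-1,5,6-trimethyl-1,2,3,5,6,7,8,8a-octahydronaphthalene-1-carboxylate | COC(=O)[C@@]1(C)CCC=C2[C@@H]1CC[C@@H](C)[C@]2(C)CCB3C4CCCC3CCC4 | intermediate
21 | methyl (1S,5S,6R,8aS)-5-[(E)-5-methoxy-3-methyl-5-oxopent-3-en-1-yl]-1,5,6-trimethyl-1,2,3,5,6,7,8,8a-octahydronaphthalene-1-carboxylate | COC(=O)[C@@]1(C)CCC=C2[C@@H]1CC[C@@H](C)[C@]2(C)CC/C(C)=C/C(=O)OC | intermediate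
22 | methyl (1S,5S,6R,8aS)-5-[(E)-5-hydroxy-3-methylpent-3-en-1-yl]-1,5,6-trimethyl-1,2,3,5,6,7,8,8a-octahydronaphthalene-1-carboxylate | COC(=O)[C@@]1(C)CCC=C2[C@@H]1CC[C@@H](C)[C@]2(C)CC/C(C)=C/CO | intermediate
23 | (1S,5S,6R,8aS)-5-[(E)-5-hydroxy-3-methylpent-3-en-1-yl]-1,5,6-trimethyl-1,2,3,5,6,7,8,8a-octahydronaphthalene-1-carboxylic acid | OC(=O)[C@@]1(C)CCC=C2[C@@H]1CC[C@@H](C)[C@]2(C)CC/C(C)=C/CO | intermediate
24 | propionic anhydride | CCC(=O)OC(=O)CC | starting material
25 | (1S,5S,6R,8aS)-1,5,6-trimethyl-5-[(E)-3-methyl-5-(propanoyloxy)pent-3-en-1-yl]-1,2,3,5,6,7,8,8a-octahydronaphthalene-1-carboxylic acid | CCC(=O)OC/C=C(\C)CC[C@]1(C)C2=CCC[C@](C)(C(=O)O)[C@H]2CC[C@H]1C | target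

Total step count: 14. Longest linear sequence: 13 (steps 1–9 and 11–14).

Steps most likely to fail

Step 7. Enolisation of the hindered enone by the basic vinyl reagent, or 1,2-addition, may outrun transfer of vinyl to the fully substituted β-carbon. The fallback replaces organocopper chemistry by a sigmatropic shift. It sets out from 13 and comes back at 21.
- LiBH(s-Bu)3 (THF, −78 °C) attacks the ketone equatorially. It gives the axial allylic alcohol methyl (1S,4R,6R,8aS)-4-hydroxy-1,5,6-trimethyl-1,2,3,4,6,7,8,8a-octahydronaphthalene-1-carboxylate F1.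
- A Johnson–Claisen rearrangement (MeC(OEt)3, cat. EtCO2H, 140 °C) carries the C1–O chirality suprafacially to C9 and creates the C1=C10 olefin at the same time. The product is methyl (1S,5S,6R,8aS)-5-(2-ethoxy-2-oxoethyl)-1,5,6-trimethyl-1,2,3,5,6,7,8,8a-octahydronaphthalene-1-carboxylate F2.
- i-Bu2AlH reduces the less hindered ester to methyl (1S,5S,6R,8aS)-5-(2-hydroxyethyl)-1,5,6-trimethyl-1,2,3,5,6,7,8,8a-octahydronaphthalene-1-carboxylate F3.
- I2, PPh3 and imidazole give methyl (1S,5S,6R,8aS)-5-(2-iodoethyl)-1,5,6-trimethyl-1,2,3,5,6,7,8,8a-octahydronaphthalene-1-carboxylate F4.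
- Zinc insertion (Zn, LiCl, THF) gives the alkylzinc iodide of the same skeleton F5.
- Negishi coupling of this reagent with 19 (Pd(PPh3)4) gives 21.

Step 6. Addition of the stannyl radical to the enone (conjugate reduction), or N–O instead of C–N scission, may compete with denitration. The fallback removes the nitro group before any enone exists. It sets out from 8 and comes back at 13.
- The Michael addition to 9 is run alone (cat. DBU, MeCN, 0 °C) and 10 is isolated.
- Bu3SnH/AIBN denitrates this plain γ-nitro ketone to methyl (1S,2S)-1-methyl-2-(3-methyl-4-oxopentyl)-4-oxocyclohexane-1-carboxylate F6.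
- NaOMe in MeOH at reflux closes ring B by aldol condensation to 13.

Step 5. Retro-Michael loss of the nitroalkyl unit at the temperature needed for dehydration, or stalling at the ketol stage, may break the domino. The fallback makes the C6–C7 bond by radical chemistry from a temporary three-membered ring and closes ring B under acid. It sets out from 6 and comes back at 13.
- Corey–Chaykovsky cyclopropanation (Me3S(O)I, NaH, DMSO) gives the cyclopropyl ketone methyl 2-methyl-5-oxobicyclo[4.1.0]heptane-2-carboxylate, with the CH2 bridge trans to the ester F7.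
- Me3SiI opens the external C10–C6 bond to methyl (1S,2S)-2-(iodomethyl)-1-methyl-4-(trimethylsilyloxy)cyclohex-3-ene-1-carboxylate F8.
- Aqueous work-up gives methyl (1S,2S)-2-(iodomethyl)-1-methyl-4-oxocyclohexane-1-carboxylate F9.
- Giese addition of the C6 radical to 9 (Bu3SnH, AIBN) gives the diketone F6.
- p-TsOH in toluene with removal of water gives 13.

Further compounds
F1 | step 7 | methyl (1S,4R,6R,8aS)-4-hydroxy-1,5,6-trimethyl-1,2,3,4,6,7,8,8a-octahydronaphthalene-1-carboxylate | COC(=O)[C@@]1(C)CC[C@@H](O)C2=C(C)[C@H](C)CC[C@H]12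
F2 | step 7 | methyl (1S,5S,6R,8aS)-5-(2-ethoxy-2-oxoethyl)-1,5,6-trimethyl-1,2,3,5,6,7,8,8a-octahydronaphthalene-1-carboxylate | COC(=O)[C@@]1(C)CCC=C2[C@@H]1CC[C@@H](C)[C@]2(C)CC(=O)OCC
F3 | step 7 | methyl (1S,5S,6R,8aS)-5-(2-hydroxyethyl)-1,5,6-trimethyl-1,2,3,5,6,7,8,8a-octahydronaphthalene-1-carboxylate | COC(=O)[C@@]1(C)CCC=C2[C@@H]1CC[C@@H](C)[C@]2(C)CCO
F4 | step 7 | methyl (1S,5S,6R,8aS)-5-(2-iodoethyl)-1,5,6-trimethyl-1,2,3,5,6,7,8,8a-octahydronaphthalene-1-carboxylate | COC(=O)[C@@]1(C)CCC=C2[C@@H]1CC[C@@H](C)[C@]2(C)CCI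
F5 | step 7 | alkylzinc iodide derived from F4 | COC(=O)[C@@]1(C)CCC=C2[C@@H]1CC[C@@H](C)[C@]2(C)CC[Zn]I
F6 | step 6 | methyl (1S,2S)-1-methyl-2-(3-methyl-4-oxopentyl)-4-oxocyclohexane-1-carboxylate | COC(=O)[C@@]1(C)CCC(=O)C[C@@H]1CCC(C)C(C)=O
F7 | step 5 | methyl 2-methyl-5-oxobicyclo[4.1.0]heptane-2-carboxylate, CH2 bridge trans to the ester | COC(=O)[C@@]1(C)CCC(=O)[C@@H]2C[C@H]12
F8 | step 5 | methyl (1S,2S)-2-(iodomethyl)-1-methyl-4-(trimethylsilyloxy)cyclohex-3-ene-1-carboxylate | COC(=O)[C@@]1(C)CCC(O[Si](C)(C)C)=C[C@@H]1CI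
F9 | step 5 | methyl (1S,2S)-2-(iodomethyl)-1-methyl-4-oxocyclohexane-1-carboxylate | COC(=O)[C@@]1(C)CCC(=O)C[C@@H]1CI
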